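Everything rests on opening ring A, the pyranone of the 3-aryloxycoumarin half (unit A), at its O1–C8a bond: O1 is treated as an oxygen atom inserted between the carbonyl C2 and the arene carbon C8a. Because C8a has a methoxy group ortho (C8) and another para (C6), it is an excellent migrating group, so a Baeyer–Villiger oxidation converts a five-membered aryl ketone into the six-membered lactone in one operation. The precursor is a racemic 6-acetoxy-5,7-dimethoxyindan-1-one carrying the 7-oxygen of isofraxidin (unit B) at C2, made from sinapic acid and isofraxidin by etherification of an alpha-bromo ketone.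

Key step: step 6

Assumption: the target is achiral; compounds 5, 7 and 9 are racemates and 8 is a mixture of racemic diastereomers, and their stereocentre (C2 of the indanone, C3 of the lactone) is erased in step 7. The acetate is kept as the phenol protecting group because it is electron-withdrawing, stable to acid, peracid and DDQ, and removable at the end under conditions the coumarin lactones tolerate.

Step 1
Reactants: 1 sinapic acid
Product: 2 3-(4-hydroxy-3,5-dimethoxyphenyl)propanoic acid
Conditions: H2 (1 atm), 10% Pd/C, MeOH, rt
Reagents that add atoms: none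
Why: Heterogeneous catalytic hydrogenation saturates the conjugated C=C of the cinnamic acid under conditions that leave the arene, the phenol, the methyl ethers and the carboxylic acid untouched.

Step 2
Reactants: 2 3-(4-hydroxy-3,5-dimethoxyphenyl)propanoic acid
Product: 3 6-hydroxy-5,7-dimethoxyindan-1-one
Conditions: P2O5/MeSO3H (Eaton's reagent), 60 °C; ice-water quench
Reagents that add atoms: none
Why: Intramolecular Friedel–Crafts acylation through the mixed anhydride or acylium ion closes the five-membered ketone at either of the two equivalent positions ortho to the side chain, each of which is ortho to one methoxy group and para to the other, so that only one indanone can form and the free phenol, meta to the site of attack, is tolerated.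

Step 3
Reactants: 3 6-hydroxy-5,7-dimethoxyindan-1-one
Product: 4 6-acetoxy-5,7-dimethoxyindan-1-one
Conditions: Ac2O, pyridine, DMAP (cat.), CH2Cl2, 0 °C → rt
Reagents that add atoms: acetic anhydride, CC(=O)OC(C)=O
Why: DMAP-catalysed O-acylation of the only hydroxyl group gives an aryl acetate that masks the phenol for the etherification in step 5 and lowers the electron density of the ring, which guards it against ring bromination in step 4 and against the peracid in step 6.

Step 4
Reactants: 4 6-acetoxy-5,7-dimethoxyindan-1-one
Product: 5 rac-6-acetoxy-2-bromo-5,7-dimethoxyindan-1-one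
Conditions: CuBr2 (2.0 equiv), EtOAc/CHCl3 (1:1), reflux
Reagents that add atoms: copper dibromide CuBr2, [Cu+2].[Br-].[Br-]
Why: CuBr2-mediated alpha-bromination of an aryl ketone proceeds through the enol at C2, the only enolisable position, and stops at the monobromide with two equivalents of CuBr2, and the new stereocentre at C2 is formed as the racemate, which is acceptable because it is erased in step 7.

Step 5
Reactants: 5 rac-6-acetoxy-2-bromo-5,7-dimethoxyindan-1-one; 6 isofraxidin (7-hydroxy-6,8-dimethoxycoumarin)
Product: 7 rac-6-acetoxy-2-[(6,8-dimethoxy-2-oxo-2H-chromen-7-yl)oxy]-5,7-dimethoxyindan-1-one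
Conditions: K2CO3 (1.5 equiv), dry acetone, rt → 40 °C, N2
Reagents that add atoms: none
Why: Williamson ether synthesis by SN2 displacement at the carbonyl-activated secondary bromide works because the phenoxide of 6 is a weak, vinylogous-carboxylate base that disfavours elimination of HBr, and acetyl transfer from 5 is thermodynamically uphill since 6 is the more acidic phenol; the centre at C2 remains racemic.

Step 6
Reactants: 7 rac-6-acetoxy-2-[(6,8-dimethoxy-2-oxo-2H-chromen-7-yl)oxy]-5,7-dimethoxyindan-1-one
Product: 9 rac-7-acetoxy-3-[(6,8-dimethoxy-2-oxo-2H-chromen-7-yl)oxy]-6,8-dimethoxy-3,4-dihydrocoumarin, via Criegee peroxyhemiketal 8 (not isolated)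
Conditions: mCPBA (2 equiv), CF3CO2H, CH2Cl2, 0 °C → rt, dark; aq. Na2SO3/NaHCO3 work-up
Reagents that add atoms: mCPBA (3-chloroperoxybenzoic acid), OOC(=O)c1cccc(Cl)c1
Why: Protonation by CF3CO2H activates the ketone C1 of 7 toward addition of mCPBA, and the resulting Criegee peroxyhemiketal 8 rearranges by a concerted 1,2-shift of the aryl carbon C7a from C1 to the proximal peroxide oxygen, anti-periplanar to the breaking O–O bond, with loss of 3-chlorobenzoate. The closest known reaction type is the Baeyer–Villiger oxidation of 1-indanones to 3,4-dihydrocoumarins, in line with the general preference for migration of ortho- and para-alkoxyaryl groups in Baeyer–Villiger oxidations of aryl ketones. Ring A is closed not by a cyclisation but by ring expansion: one oxygen atom is inserted into the C1–C7a bond of the cyclopentanone, which creates O1–C8a and O1–C2 of the six-membered dihydropyranone. No stereocentre is formed; C2 of the indanone is a spectator, becomes C3 of the lactone as the racemate, and is erased in step 7. The step needs migration of C7a in preference to C2 and oxidation of the ketone in preference to the arenes and the alkene of unit B. The methoxy groups ortho (indanone C7) and para (indanone C5) to C7a stabilise the positive charge that builds up on the migrating aryl carbon, whereas C2 carries an inductively withdrawing aryloxy group whose oxygen lone pair is delocalised into the coumarin of unit B, and the acetate together with the electron-poor pyranone alkene of unit B keeps the remainder inert to the electrophilic peracid.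

Step 7
Reactants: 9 rac-7-acetoxy-3-[(6,8-dimethoxy-2-oxo-2H-chromen-7-yl)oxy]-6,8-dimethoxy-3,4-dihydrocoumarin
Product: 10 7-acetoxy-3-[(6,8-dimethoxy-2-oxo-2H-chromen-7-yl)oxy]-6,8-dimethoxycoumarin
Conditions: DDQ (1.5 equiv), 1,4-dioxane, reflux
Reagents that add atoms: none
Why: DDQ dehydrogenation of a 3,4-dihydrocoumarin removes hydride from the benzylic C4 and a proton from the acidic C3, is driven by formation of the conjugated coumarin, leaves the aryl acetate, the aryl ether and the second coumarin untouched, and erases the stereocentre at C3.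

Step 8
Reactants: 10 7-acetoxy-3-[(6,8-dimethoxy-2-oxo-2H-chromen-7-yl)oxy]-6,8-dimethoxycoumarin
Product: 11 7-hydroxy-3-[(6,8-dimethoxy-2-oxo-2H-chromen-7-yl)oxy]-6,8-dimethoxy-2H-chromen-2-one (target)
Conditions: K2CO3 (cat.), MeOH, 0 °C; then 1 M HCl
Reagents that add atoms: none
Why: Carbonate-catalysed transesterification cleaves the aryl acetate much faster than the coumarin lactones because its leaving group is a phenoxide conjugated to the pyranone carbonyl, and the acidic work-up recloses any lactone that has opened, since the cis geometry of C3=C4 is retained.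

Compound list
1 | sinapic acid, (E)-3-(4-hydroxy-3,5-dimethoxyphenyl)prop-2-enoic acid | COc1cc(/C=C/C(=O)O)cc(OC)c1O | starting material
2 | 3-(4-hydroxy-3,5-dimethoxyphenyl)propanoic acid | COc1cc(CCC(=O)O)cc(OC)c1O | intermediate
3 | 6-hydroxy-5,7-dimethoxyindan-1-one | COc1cc2c(c(OC)c1O)C(=O)CC2 | intermediate
4 | 6-acetoxy-5,7-dimethoxyindan-1-one | CC(=O)Oc1c(OC)cc2c(c1OC)C(=O)CC2 | intermediate
5 | rac-6-acetoxy-2-bromo-5,7-dimethoxyindan-1-one | CC(=O)Oc1c(OC)cc2c(c1OC)C(=O)C(Br)C2 | intermediate
6 | isofraxidin, 7-hydroxy-6,8-dimethoxy-2H-chromen-2-one | COc1cc2ccc(=O)oc2c(OC)c1O | starting material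
7 | rac-6-acetoxy-2-[(6,8-dimethoxy-2-oxo-2H-chromen-7-yl)oxy]-5,7-dimethoxyindan-1-one | CC(=O)Oc1c(OC)cc2c(c1OC)C(=O)C(Oc1c(OC)cc3ccc(=O)oc3c1OC)C2 | intermediate
8 | Criegee peroxyhemiketal of 7: 1-hydroxy-1-(3-chlorobenzoylperoxy) adduct at the indanone carbonyl carbon, mixture of racemic diastereomers, not isolated | CC(=O)Oc1c(OC)cc2c(c1OC)C(O)(OOC(=O)c1cccc(Cl)c1)C(Oc1c(OC)cc3ccc(=O)oc3c1OC)C2 | intermediate
9 | rac-7-acetoxy-3-[(6,8-dimethoxy-2-oxo-2H-chromen-7-yl)oxy]-6,8-dimethoxy-3,4-dihydrocoumarin (chroman-2-one) | CC(=O)Oc1c(OC)cc2c(c1OC)OC(=O)C(Oc1c(OC)cc3ccc(=O)oc3c1OC)C2 | intermediate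
10 | 7-acetoxy-3-[(6,8-dimethoxy-2-oxo-2H-chromen-7-yl)oxy]-6,8-dimethoxycoumarin | CC(=O)Oc1c(OC)cc2cc(Oc3c(OC)cc4ccc(=O)oc4c3OC)c(=O)oc2c1OC | intermediate
11 | 7-hydroxy-3-[(6,8-dimethoxy-2-oxo-2H-chromen-7-yl)oxy]-6,8-dimethoxy-2H-chromen-2-one | COc1cc2cc(Oc3c(OC)cc4ccc(=O)oc4c3OC)c(=O)oc2c(OC)c1O | target

Total step count: 8
Longest linear sequence: 8 steps (1 → 11); isofraxidin 6 enters in step 5.

Steps most likely to fail

Step 6. The C2 carbon could migrate in place of C7a, which would give an isochromanone-type acylal. The peracid could also hydroxylate one of the electron-rich arenes before the rather unreactive, vinylogous-ester-like ketone has been consumed. The fallback builds ring A by condensation instead of oxygen insertion; it sets out from 6 and comes back at 10. Isofraxidin 6 is O-alkylated with tert-butyl bromoacetate (K2CO3, acetone) to tert-butyl 2-[(6,8-dimethoxy-2-oxo-2H-chromen-7-yl)oxy]acetate F1, and the ester is cleaved with CF3CO2H in CH2Cl2 to 2-[(6,8-dimethoxy-2-oxo-2H-chromen-7-yl)oxy]acetic acid F2. In parallel, commercial syringaldehyde is brominated (Br2, AcOH) to 2-bromo-4-hydroxy-3,5-dimethoxybenzaldehyde F3, and Ullmann-type hydroxylation (aq. NaOH, Cu powder, reflux) converts it into 2,4-dihydroxy-3,5-dimethoxybenzaldehyde F4. Perkin-type condensation of F2 with F4 (Ac2O, Et3N, 120 °C) acetylates the 4-hydroxyl, condenses the activated methylene with the aldehyde and lactonises; this gives 10 directly and bypasses steps 6 and 7.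

Step 7. Hydride abstraction from C4 may be slow because the substituent para to C4a is only an acetoxy group, and prolonged heating with DDQ may lead to over-oxidation or charge-transfer decomposition of the electron-rich rings. The fallback replaces the dehydrogenation by a selenoxide elimination; it sets out from 9 and comes back at 10. Kinetic enolisation of 9 with LiHMDS in THF at −78 °C (the alpha-aryloxy lactone C–H is more acidic than the acetate methyl) and trapping with PhSeBr gives rac-7-acetoxy-3-[(6,8-dimethoxy-2-oxo-2H-chromen-7-yl)oxy]-6,8-dimethoxy-3-(phenylselanyl)chroman-2-one F5. Oxidation with H2O2 in CH2Cl2 at 0 °C gives the corresponding selenoxide F6, which is not isolated and undergoes syn-elimination toward the C4 hydrogens below room temperature to give 10.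

Step 5. Substitution by the doubly ortho-substituted, weakly nucleophilic phenoxide may be slow, so that elimination of HBr to an unstable indenone or migration of the acetyl group between the two phenols could take over. The fallback forms the same C2–O bond under neutral redox-condensation conditions; it sets out from 4 and comes back at 7. Ketone 4 is converted with TMSOTf and Et3N (CH2Cl2, 0 °C) into its trimethylsilyl enol ether, 4,6-dimethoxy-3-(trimethylsilyloxy)-1H-inden-5-yl acetate F7. Rubottom oxidation (mCPBA, NaHCO3, CH2Cl2, 0 °C) gives rac-6-acetoxy-5,7-dimethoxy-2-(trimethylsilyloxy)indan-1-one F8, and dilute HCl in THF liberates rac-6-acetoxy-2-hydroxy-5,7-dimethoxyindan-1-one F9. Mitsunobu etherification of F9 with isofraxidin 6 (PPh3, DIAD, THF, 0 °C → rt), for which the acidic phenol is a suitable pronucleophile, gives 7.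

Further compounds
F1 | step 6 | tert-butyl 2-[(6,8-dimethoxy-2-oxo-2H-chromen-7-yl)oxy]acetate | CC(C)(C)OC(=O)COc1c(OC)cc2ccc(=O)oc2c1OC
F2 | step 6 | 2-[(6,8-dimethoxy-2-oxo-2H-chromen-7-yl)oxy]acetic acid | OC(=O)COc1c(OC)cc2ccc(=O)oc2c1OC
F3 | step 6 | 2-bromo-4-hydroxy-3,5-dimethoxybenzaldehyde | COc1cc(C=O)c(Br)c(OC)c1O
F4 | step 6 | 2,4-dihydroxy-3,5-dimethoxybenzaldehyde | COc1cc(C=O)c(O)c(OC)c1O
F5 | step 7 | rac-7-acetoxy-3-[(6,8-dimethoxy-2-oxo-2H-chromen-7-yl)oxy]-6,8-dimethoxy-3-(phenylselanyl)chroman-2-one | CC(=O)Oc1c(OC)cc2c(c1OC)OC(=O)C([Se]c1ccccc1)(Oc1c(OC)cc3ccc(=O)oc3c1OC)C2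
F6 | step 7 | selenoxide of F5, mixture of diastereomers, not isolated | CC(=O)Oc1c(OC)cc2c(c1OC)OC(=O)C([Se](=O)c1ccccc1)(Oc1c(OC)cc3ccc(=O)oc3c1OC)C2
F7 | step 5 | 4,6-dimethoxy-3-(trimethylsilyloxy)-1H-inden-5-yl acetate | CC(=O)Oc1c(OC)cc2c(c1OC)C(O[Si](C)(C)C)=CC2
F8 | step 5 | rac-6-acetoxy-5,7-dimethoxy-2-(trimethylsilyloxy)indan-1-one | CC(=O)Oc1c(OC)cc2c(c1OC)C(=O)C(O[Si](C)(C)C)C2
F9 | step 5 | rac-6-acetoxy-2-hydroxy-5,7-dimethoxyindan-1-one | CC(=O)Oc1c(OC)cc2c(c1OC)C(=O)C(O)C2
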